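**Retrosynthetic overview**
- Target 26 ← 24 (hydrogenolysis, then protonation) ← 22 (sulfation of O3) ← 21 (MOM removal). O3 is the only oxygen not under benzyl, so the sulfate is placed without a regiochemical choice.
- Feature used: in ring A the ring oxygen O1 (on C8a) and the acyl carbon C4 (on C4a) sit on neighbouring carbons, with the C5 oxygen next to C4a. This is the pattern a 3-alkoxyaryne gives when an O–C(=O) unit adds across it with oxygen at the remote carbon.
- Key disconnection of ring C at O1–C8a, C4–C4a and O1–C2: the aryne from silyl triflate 8 (ring A) plus β-methoxy acrylic acid 17 (O1, C2, C3, C4, the C4 oxygen and ring B).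
- 8 comes from 3,5-bis(benzyloxy)phenol 1 by carbamate-directed ortho-silylation and triflation. 17 comes from methyl glycolate 9 and 4-(benzyloxy)benzoyl chloride 11 by MOM protection, C-aroylation, enol O-methylation and saponification.
- Ring order: rings A and B are bought; ring C is the only ring formed (step 8).

Key step: step 8

Remark: the target is drawn as the free hydrogen sulfate; the sulfate is carried as its sodium salt and protonated only in the last operation, because the free acid is prone to autocatalytic hydrolysis.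
Remark: the enol ether in 15 to 18 is drawn Z (OMe cis to OMOM); the E isomer would converge to the same product in step 8.

**Step 1**
Reactants: 1 3,5-bis(benzyloxy)phenol
Product: 2 3,5-bis(benzyloxy)phenyl isopropylcarbamate
Conditions: i-PrNCO (1.5 equiv), Et3N (0.2 equiv), CH2Cl2, rt
Reagents that add atoms: isopropyl isocyanate, CC(C)N=C=O
Why: Amine-catalysed addition of the phenol to the isocyanate (carbamoylation) should give the N-isopropyl carbamate, a strong ortho-directing group that can later be removed under mild base.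

**Step 2**
Reactants: 2 3,5-bis(benzyloxy)phenyl isopropylcarbamate
Product: 6 3,5-bis(benzyloxy)-2-(trimethylsilyl)phenyl isopropylcarbamate, via N-silyl carbamate 3 (not isolated), via aryllithium 4 (not isolated), via N-silyl arylsilane 5 (not isolated)
Conditions: TBSOTf, TMEDA, Et2O, 0 °C to rt; n-BuLi, TMEDA, −78 °C; TMSCl, −78 °C to rt; aq NaHSO4 work-up
Reagents that add atoms: chlorotrimethylsilane, C[Si](C)(C)Cl
Why: Directed ortho-metalation, in which N-silylation masks the carbamate N–H, n-BuLi/TMEDA removes the ring proton at C2 (flanked and acidified by the carbamate and a benzyloxy group) faster than a benzylic proton at −78 °C, TMSCl traps 4 before an anionic ortho-Fries shift can occur, and the N–Si bond of 5 is hydrolysed on acidic work-up.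

**Step 3**
Reactants: 6 3,5-bis(benzyloxy)-2-(trimethylsilyl)phenyl isopropylcarbamate
Product: 8 3,5-bis(benzyloxy)-2-(trimethylsilyl)phenyl trifluoromethanesulfonate, via silylphenol 7 (not isolated)
Conditions: Et2NH, DBU, MeCN, 40 °C; then PhNTf2, rt
Reagents that add atoms: N-phenylbis(trifluoromethanesulfonimide), O=S(=O)(N(c1ccccc1)S(=O)(=O)C(F)(F)F)C(F)(F)F
Why: Base-induced E1cB loss of isopropyl isocyanate (scavenged by diethylamine as a urea) should free the phenoxide of 7 without touching the aryl–silicon bond, and triflation of that phenoxide with PhNTf2 in the same flask gives the ortho-silyl aryl triflate.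

**Step 4**
Reactants: 9 methyl glycolate
Product: 10 methyl 2-(methoxymethoxy)acetate
Conditions: MOMCl, i-Pr2NEt, CH2Cl2, 0 °C to rt
Reagents that add atoms: chloromethyl methyl ether, COCCl
Why: Alkylation of the primary alcohol with chloromethyl methyl ether and a hindered amine base (MOM protection) gives an acetal that tolerates the enolate chemistry ahead and is orthogonal to the benzyl ethers.

**Step 5**
Reactants: 10 methyl 2-(methoxymethoxy)acetate (2.1 equiv); 11 4-(benzyloxy)benzoyl chloride
Product: 13 methyl 3-[4-(benzyloxy)phenyl]-2-(methoxymethoxy)-3-oxopropanoate (racemic), via lithium enolate 12 (not isolated)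
Conditions: LiN(SiMe3)2 (2.1 equiv), THF, −78 °C; then 11, −78 to −40 °C; aq NH4Cl
Reagents that add atoms: none
Why: Crossed Claisen-type C-acylation of the lithium ester enolate by the non-enolisable aroyl chloride should give the β-keto ester, the second equivalent of enolate taking up the acidic proton of the product, and the new stereocenter at C2 is formed racemic and erased in step 6.

**Step 6**
Reactants: 13 methyl 3-[4-(benzyloxy)phenyl]-2-(methoxymethoxy)-3-oxopropanoate
Product: 15 methyl (Z)-3-[4-(benzyloxy)phenyl]-3-methoxy-2-(methoxymethoxy)acrylate, via potassium enolate 14 (not isolated)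
Conditions: KN(SiMe3)2, 18-crown-6, THF, −78 °C; then MeOTf, −78 to 0 °C
Reagents that add atoms: methyl trifluoromethanesulfonate, COS(=O)(=O)C(F)(F)F
Why: O-alkylation of a dissociated β-keto ester enolate, where the crown-separated potassium enolate should react with the hard electrophile MeOTf at oxygen and not at the fully substituted carbon, the W-shaped free enolate favouring the Z enol ether.

**Step 7**
Reactants: 15 methyl (Z)-3-[4-(benzyloxy)phenyl]-3-methoxy-2-(methoxymethoxy)acrylate
Product: 17 (Z)-3-[4-(benzyloxy)phenyl]-3-methoxy-2-(methoxymethoxy)acrylic acid, via lithium carboxylate 16 (not isolated)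
Conditions: LiOH·H2O, THF–MeOH–H2O, 45 °C; then 1 M aq HCl to pH 4, 0 °C
Reagents that add atoms: lithium hydroxide, [Li+].[OH-]
Why: Saponification (ester hydrolysis by acyl–oxygen cleavage) should proceed because the fully substituted, donor-bearing β-carbon resists conjugate attack by hydroxide, and acidifying only to pH 4 in the cold spares the enol ether and the MOM acetal.

**Step 8**
Reactants: 17 (Z)-3-[4-(benzyloxy)phenyl]-3-methoxy-2-(methoxymethoxy)acrylic acid; 8 3,5-bis(benzyloxy)-2-(trimethylsilyl)phenyl trifluoromethanesulfonate (1.5 equiv)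
Product: 21 5,7-bis(benzyloxy)-2-[4-(benzyloxy)phenyl]-3-(methoxymethoxy)-4H-chromen-4-one, via cesium carboxylate 18 (not isolated), via aryne 19 (not isolated), via acylphenoxide 20 (not isolated)
Conditions: Cs2CO3 (0.5 equiv), MeOH, rt, evaporate, PhMe azeotrope; then 8, CsF (3 equiv), THF, 100 °C, sealed tube
Reagents that add atoms: none
Why: Proposed new method: fluoride removes the trimethylsilyl group of 8 and triflate departs to give aryne 19, a carboxylate oxygen of 18 adds to the aryne carbon that becomes C8a, the aryl anion at C4a attacks the ester carbonyl through a four-membered transition state and the acyl C–O bond breaks (an anionic Fries-type 1,3-acyl shift), leaving phenoxide 20. The closest known reaction type is the fluoride-mediated insertion of arynes into the C–O bond of carboxylic acids, which gives ortho-hydroxyaryl ketones and runs on to chromanones and flavones with acrylic and propiolic acids; a tetrasubstituted β-methoxy acrylate with closure by addition–elimination has not been shown. Ring C then closes by 6-endo-trig conjugate addition of the phenoxide oxygen of 20 to the β-carbon (C2), and loss of methoxide restores the enone, so the enol ether geometry does not matter and no stereocenter is formed. The step needs regioselective addition to the unsymmetrical aryne, which the benzyloxy group next to the triple bond should secure by distorting the aryne so that the nucleophile enters at the remote carbon and the charge builds on the carbon beside the inductively withdrawing C–O bond. It also needs attack of the aryl anion on the ester carbonyl in preference to protonation or attack at the β-carbon, which the proton-free cesium salt, the absence of α-hydrogens and the Z conformation of the aryl ester (β-carbon held away from the anion and deactivated by its methoxy donor) should favour.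

**Step 9**
Reactants: 21 5,7-bis(benzyloxy)-2-[4-(benzyloxy)phenyl]-3-(methoxymethoxy)-4H-chromen-4-one
Product: 22 5,7-bis(benzyloxy)-2-[4-(benzyloxy)phenyl]-3-hydroxy-4H-chromen-4-one
Conditions: HCl (1.25 M in MeOH), CH2Cl2, rt
Reagents that add atoms: none
Why: Acid-catalysed transacetalisation of the MOM ether to dimethoxymethane in methanol (acetal cleavage) should free the 3-hydroxyl, while the benzyl aryl ethers, which need far stronger acid, stay in place.

**Step 10**
Reactants: 22 5,7-bis(benzyloxy)-2-[4-(benzyloxy)phenyl]-3-hydroxy-4H-chromen-4-one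
Product: 24 sodium 5,7-bis(benzyloxy)-2-[4-(benzyloxy)phenyl]-4-oxo-4H-chromen-3-yl sulfate, via pyridinium sulfate 23 (not isolated)
Conditions: SO3·pyridine (5 equiv), pyridine–DMF, 50 °C; then aq NaHCO3
Reagents that add atoms: sulfur trioxide pyridine complex, [O-]S(=O)(=O)[n+]1ccccc1; sodium hydrogen carbonate, [Na+].OC([O-])=O
Why: O-sulfation with the sulfur trioxide–pyridine complex at the only free hydroxyl (O3) should give the pyridinium sulfate, and exchange to the sodium salt removes pyridine, which would otherwise inhibit the palladium catalyst of the last step.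

**Step 11**
Reactants: 24 sodium 5,7-bis(benzyloxy)-2-[4-(benzyloxy)phenyl]-4-oxo-4H-chromen-3-yl sulfate
Product: 26 kaempferol 3-O-sulfate (5,7-dihydroxy-2-(4-hydroxyphenyl)-4-oxo-4H-chromen-3-yl hydrogen sulfate), via sodium kaempferol 3-O-sulfate 25 (not isolated)
Conditions: H2 (1 atm), 10% Pd/C, MeOH–THF, rt; filter; then aq HCl (1.0 equiv), 0 °C, C18 desalting, lyophilise
Reagents that add atoms: none
Why: Hydrogenolysis of the three benzyl aryl ethers over Pd/C should leave the sulfate monoester and the tetrasubstituted C2=C3 bond untouched, and one equivalent of cold acid then protonates the sulfate to the free hydrogen sulfate.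

**Compound list**
1 | 3,5-bis(benzyloxy)phenol | Oc1cc(OCc2ccccc2)cc(OCc2ccccc2)c1 | starting material
2 | 3,5-bis(benzyloxy)phenyl isopropylcarbamate | CC(C)NC(=O)Oc1cc(OCc2ccccc2)cc(OCc2ccccc2)c1 | intermediate
3 | 3,5-bis(benzyloxy)phenyl N-(tert-butyldimethylsilyl)-N-isopropylcarbamate | CC(C)N(C(=O)Oc1cc(OCc2ccccc2)cc(OCc2ccccc2)c1)[Si](C)(C)C(C)(C)C | intermediate (not isolated)
4 | 2-lithio-3,5-bis(benzyloxy)phenyl N-(tert-butyldimethylsilyl)-N-isopropylcarbamate | [Li]c1c(OC(=O)N(C(C)C)[Si](C)(C)C(C)(C)C)cc(OCc2ccccc2)cc1OCc1ccccc1 | intermediate (not isolated)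
5 | 3,5-bis(benzyloxy)-2-(trimethylsilyl)phenyl N-(tert-butyldimethylsilyl)-N-isopropylcarbamate | C[Si](C)(C)c1c(OC(=O)N(C(C)C)[Si](C)(C)C(C)(C)C)cc(OCc2ccccc2)cc1OCc1ccccc1 | intermediate (not isolated)
6 | 3,5-bis(benzyloxy)-2-(trimethylsilyl)phenyl isopropylcarbamate | C[Si](C)(C)c1c(OC(=O)NC(C)C)cc(OCc2ccccc2)cc1OCc1ccccc1 | intermediate
7 | 3,5-bis(benzyloxy)-2-(trimethylsilyl)phenol | C[Si](C)(C)c1c(O)cc(OCc2ccccc2)cc1OCc1ccccc1 | intermediate (not isolated)
8 | 3,5-bis(benzyloxy)-2-(trimethylsilyl)phenyl trifluoromethanesulfonate | C[Si](C)(C)c1c(OS(=O)(=O)C(F)(F)F)cc(OCc2ccccc2)cc1OCc1ccccc1 | intermediate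
9 | methyl glycolate | COC(=O)CO | starting material
10 | methyl 2-(methoxymethoxy)acetate | COCOCC(=O)OC | intermediate
11 | 4-(benzyloxy)benzoyl chloride | O=C(Cl)c1ccc(OCc2ccccc2)cc1 | starting material
12 | lithium enolate of methyl 2-(methoxymethoxy)acetate (geometry of no consequence) | [Li]OC(OC)=COCOC | intermediate (not isolated)
13 | methyl 3-[4-(benzyloxy)phenyl]-2-(methoxymethoxy)-3-oxopropanoate (racemic) | COCOC(C(=O)OC)C(=O)c1ccc(OCc2ccccc2)cc1 | intermediate
14 | potassium (Z)-1-[4-(benzyloxy)phenyl]-3-methoxy-2-(methoxymethoxy)-3-oxoprop-1-en-1-olate | COC(=O)/C(OCOC)=C(/[O-])c1ccc(OCc2ccccc2)cc1.[K+] | intermediate (not isolated)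
15 | methyl (Z)-3-[4-(benzyloxy)phenyl]-3-methoxy-2-(methoxymethoxy)acrylate | COC(=O)/C(OCOC)=C(/OC)c1ccc(OCc2ccccc2)cc1 | intermediate
16 | lithium (Z)-3-[4-(benzyloxy)phenyl]-3-methoxy-2-(methoxymethoxy)acrylate | [Li+].[O-]C(=O)/C(OCOC)=C(/OC)c1ccc(OCc2ccccc2)cc1 | intermediate (not isolated)
17 | (Z)-3-[4-(benzyloxy)phenyl]-3-methoxy-2-(methoxymethoxy)acrylic acid | OC(=O)/C(OCOC)=C(/OC)c1ccc(OCc2ccccc2)cc1 | intermediate
18 | cesium (Z)-3-[4-(benzyloxy)phenyl]-3-methoxy-2-(methoxymethoxy)acrylate | [Cs+].[O-]C(=O)/C(OCOC)=C(/OC)c1ccc(OCc2ccccc2)cc1 | intermediate (not isolated)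
19 | 3,5-bis(benzyloxy)benzyne (1,2-didehydro-3,5-bis(benzyloxy)benzene) | C1#CC(OCc2ccccc2)=CC(OCc2ccccc2)=C1 | intermediate (not isolated)
20 | cesium 3,5-bis(benzyloxy)-2-[(Z)-3-[4-(benzyloxy)phenyl]-3-methoxy-2-(methoxymethoxy)prop-2-enoyl]phenolate | [Cs+].[O-]c1cc(OCc2ccccc2)cc(OCc2ccccc2)c1C(=O)/C(OCOC)=C(/OC)c1ccc(OCc2ccccc2)cc1 | intermediate (not isolated)
21 | 5,7-bis(benzyloxy)-2-[4-(benzyloxy)phenyl]-3-(methoxymethoxy)-4H-chromen-4-one | O=c1c(OCOC)c(-c2ccc(OCc3ccccc3)cc2)oc2cc(OCc3ccccc3)cc(OCc3ccccc3)c12 | intermediate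
22 | 5,7-bis(benzyloxy)-2-[4-(benzyloxy)phenyl]-3-hydroxy-4H-chromen-4-one | O=c1c(O)c(-c2ccc(OCc3ccccc3)cc2)oc2cc(OCc3ccccc3)cc(OCc3ccccc3)c12 | intermediate
23 | pyridinium 5,7-bis(benzyloxy)-2-[4-(benzyloxy)phenyl]-4-oxo-4H-chromen-3-yl sulfate | c1cc[nH+]cc1.[O-]S(=O)(=O)Oc1c(-c2ccc(OCc3ccccc3)cc2)oc2cc(OCc3ccccc3)cc(OCc3ccccc3)c2c1=O | intermediate (not isolated)
24 | sodium 5,7-bis(benzyloxy)-2-[4-(benzyloxy)phenyl]-4-oxo-4H-chromen-3-yl sulfate | [Na+].[O-]S(=O)(=O)Oc1c(-c2ccc(OCc3ccccc3)cc2)oc2cc(OCc3ccccc3)cc(OCc3ccccc3)c2c1=O | intermediate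
25 | sodium kaempferol 3-O-sulfate | [Na+].[O-]S(=O)(=O)Oc1c(-c2ccc(O)cc2)oc2cc(O)cc(O)c2c1=O | intermediate (not isolated)
26 | kaempferol 3-O-sulfate | O=c1c(OS(=O)(=O)O)c(-c2ccc(O)cc2)oc2cc(O)cc(O)c12 | target

**Step count**
Total steps: 11 (steps 1 to 3 and steps 4 to 7 are two converging branches).
Longest linear sequence: 8 steps (steps 4 to 11, from methyl glycolate).

**Steps most likely to fail**

1. Step 8 (aryne insertion and annulation). The aryl anion may be protonated before the acyl shift, the carboxylate may add to the aryne in the wrong orientation, or the released methoxide may consume the aryne. The fallback builds ring C by known chemistry from the acetophenone side, setting out from 11 and coming back at 22, so that steps 8 and 9 are bypassed. Purchased 1-[2,4-bis(benzyloxy)-6-hydroxyphenyl]ethanone F1 is converted to its dianion (LiN(SiMe3)2, THF, −78 °C to rt) and C-aroylated by 11 to give 1-[2,4-bis(benzyloxy)-6-hydroxyphenyl]-3-[4-(benzyloxy)phenyl]propane-1,3-dione F2. Cyclodehydration (NaOAc, AcOH, 100 °C) should give 5,7-bis(benzyloxy)-2-[4-(benzyloxy)phenyl]-4H-chromen-4-one F3. Dimethyldioxirane in acetone–CH2Cl2 at 0 °C epoxidises the C2=C3 bond to the racemic 2,3-epoxyflavanone F4, which catalytic TsOH opens and tautomerises to flavonol 22.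

2. Step 2 (directed ortho-silylation). Benzylic deprotonation followed by a 1,2-Wittig rearrangement, lithiation at C4 between the two benzyloxy groups, or anionic ortho-Fries migration of the carbamoyl group may compete. The fallback replaces deprotonation by halogen–lithium exchange, setting out from 1 and coming back at 8, so that steps 1 to 3 are bypassed. Amine-catalysed ortho-bromination (NBS, catalytic i-Pr2NH, CH2Cl2, −78 to 0 °C) should give 2-bromo-3,5-bis(benzyloxy)phenol F5. Hexamethyldisilazane in THF at 70 °C gives [2-bromo-3,5-bis(benzyloxy)phenoxy]trimethylsilane F6. n-BuLi in THF at −100 °C effects bromine–lithium exchange and a retro-Brook O-to-C silyl shift to lithium 3,5-bis(benzyloxy)-2-(trimethylsilyl)phenoxide F7, which is trapped in the same flask with Tf2O to give 8.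

3. Step 7 (saponification). Hydroxide may attack the β-carbon with loss of methoxide and subsequent decarboxylation, or the enol ether and MOM acetal may hydrolyse during acidification. The fallback unmasks the acid without hydroxide, setting out from 11 and coming back at 17, so that the methyl ester series 13 and 15 is bypassed. Purchased allyl glycolate F8 is protected (MOMCl, i-Pr2NEt, CH2Cl2) as allyl 2-(methoxymethoxy)acetate F9. Its lithium enolate (LiN(SiMe3)2, THF, −78 °C) is acylated by 11 to allyl 3-[4-(benzyloxy)phenyl]-2-(methoxymethoxy)-3-oxopropanoate F10. O-methylation as in step 6 (KN(SiMe3)2, 18-crown-6, MeOTf) gives allyl (Z)-3-[4-(benzyloxy)phenyl]-3-methoxy-2-(methoxymethoxy)acrylate F11. Allyl transfer to morpholine catalysed by zerovalent palladium (Pd(PPh3)4, morpholine, THF, rt; pH 5 buffer wash) should then deliver 17.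

**Further compounds**
F1 | step 8 | 1-[2,4-bis(benzyloxy)-6-hydroxyphenyl]ethanone (purchased) | CC(=O)c1c(O)cc(OCc2ccccc2)cc1OCc1ccccc1
F2 | step 8 | 1-[2,4-bis(benzyloxy)-6-hydroxyphenyl]-3-[4-(benzyloxy)phenyl]propane-1,3-dione | O=C(CC(=O)c1ccc(OCc2ccccc2)cc1)c1c(O)cc(OCc2ccccc2)cc1OCc1ccccc1
F3 | step 8 | 5,7-bis(benzyloxy)-2-[4-(benzyloxy)phenyl]-4H-chromen-4-one | O=c1cc(-c2ccc(OCc3ccccc3)cc2)oc2cc(OCc3ccccc3)cc(OCc3ccccc3)c12
F4 | step 8 | 5,7-bis(benzyloxy)-2-[4-(benzyloxy)phenyl]-2,3-epoxychroman-4-one (racemic, cis-fused epoxide) | O=C1c2c(OCc3ccccc3)cc(OCc3ccccc3)cc2OC2(c3ccc(OCc4ccccc4)cc3)OC12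
F5 | step 2 | 2-bromo-3,5-bis(benzyloxy)phenol | Oc1cc(OCc2ccccc2)cc(OCc2ccccc2)c1Br
F6 | step 2 | [2-bromo-3,5-bis(benzyloxy)phenoxy]trimethylsilane | C[Si](C)(C)Oc1cc(OCc2ccccc2)cc(OCc2ccccc2)c1Br
F7 | step 2 | lithium 3,5-bis(benzyloxy)-2-(trimethylsilyl)phenoxide | [Li+].[O-]c1cc(OCc2ccccc2)cc(OCc2ccccc2)c1[Si](C)(C)C
F8 | step 7 | allyl glycolate (purchased) | OCC(=O)OCC=C
F9 | step 7 | allyl 2-(methoxymethoxy)acetate | COCOCC(=O)OCC=C
F10 | step 7 | allyl 3-[4-(benzyloxy)phenyl]-2-(methoxymethoxy)-3-oxopropanoate (racemic) | COCOC(C(=O)OCC=C)C(=O)c1ccc(OCc2ccccc2)cc1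
F11 | step 7 | allyl (Z)-3-[4-(benzyloxy)phenyl]-3-methoxy-2-(methoxymethoxy)acrylate | C=CCOC(=O)/C(OCOC)=C(/OC)c1ccc(OCc2ccccc2)cc1
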